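## Structural features

Flemistrictin D (19) is a 2,2-dimethyl-2H-chromene: a benzene ring (ring A: C4a, C5, C6, C7, C8, C8a) is fused across C4a–C8a to a pyran (ring B: O1, C2, C3, C4), and a 3-phenylpropanoyl chain links C6 through a ketone and two methylene groups to an unsubstituted phenyl ring. Ring A has no hydrogen left: it carries the C4 carbon (C4a), a hydroxyl (C5), the acyl group (C6), a methoxy (C7), a second hydroxyl (C8) and the ring oxygen O1 (C8a), so C5–OH and C8–OH form a para-hydroquinone. There is no stereocentre, so no stereocentres stand next to each other; the only stereo-element is the C3=C4 alkene, which the six-membered ring holds cis, and C2 is quaternary with two identical methyl groups. The fragile parts are the electron-rich hydroquinone (easily oxidised to the quinone), the styrene-like C3=C4 alkene and the tertiary allylic C2–O1 bond (both sensitive to acid and electrophiles), and, at the quinone oxidation level, the C7 methoxy group, which becomes a vinylogous ester beside the acyl group. The real difficulty is regiochemical: four oxygens of three kinds and two different carbon substituents must be placed on one benzene ring, and O1 must end up next to the C8 oxygen and not next to C6. The key step exploits the position of C3=C4 between the arene carbon C4a and the quaternary ether carbon C2: a vinyl group on C4a and a 1,1-dimethylallyl group on the C8a oxygen are the two halves of that alkene, so ring B can be closed by joining them.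

## Logic of the disconnections

19 ⇒ 18. Only the oxidation level changes: the O–H bonds at C5 and C8 are traced back to two quinone carbonyls. This keeps the air-sensitive hydroquinone out of every earlier step. The skeleton is not simplified; the forward step must deliver two hydrogens without touching the ketone or C3=C4.

18 ⇒ 17. The C8 carbonyl is traced to a C8–O–CH3 ether and the C5 carbonyl to a free phenol. The C8 oxygen can then travel as an inert methyl ether from the first compound on, which leaves one oxygen fewer to protect and to tell apart. The forward oxidation must give the para-quinone, keep the C7 methoxy (not para to the phenol) and spare the alkene.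

17 ⇒ 16. The O–CH2 bond of an acetal on the C5 oxygen is cut. The acetal is wanted in the preceding step as a directing and protecting group. Its removal must be mild enough for C3=C4 and the C2–O1 bond.

16 ⇒ 12 + 14 (through 15). The C6–C(=O) bond is cut. C6 is the only C–H of ring A in 12 and lies between two ether oxygens, so it can be turned into the carbanion 15 without a regiochemical question. This is convergent and removes nine carbons and the ketone. The demands are that metalation be faster than attack on C3=C4 and that acyl transfer stop at the ketone.

14 ⇒ 13. The amide C–N bond is cut, leading to a commercial acid. The forward step is a routine coupling.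

12 ⇒ 11. The C3=C4 double bond is cut into two terminal alkenes, which opens ring B and leaves a monocyclic arene with only heteroatom-linked or one-carbon substituents. In 11 the vinyl group sits between the acetal oxygen and the tertiary ether, and the ether oxygen is flanked on its other side by the two methoxy groups. This maps onto C5, C4a, C8a, C8 and C7 of 12, so neither structure needs correction. The forward closure must outrun sigmatropic migration of the tertiary allyl group.

11 ⇒ 10. The terminal CH2 of the C4a vinyl group is removed, leaving an aldehyde carbon. The aldehyde is the handle that earlier decides which methoxy is cleaved. The forward methylenation must work on a 2,6-dioxygenated aldehyde under base without disturbing the tertiary allyl ether.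

10 ⇒ 9. Two hydrogens are removed from the ether alkene to give an alkyne. Tertiary propargylic electrophiles etherify phenols cleanly at the tertiary carbon, whereas tertiary allylic ones tend to transpose or eliminate. The forward hydrogenation must stop at the alkene.

9 ⇒ 7 (through 8). The acetal O–CH2 bond on the C5 oxygen is exchanged for an ester O–C(=O) bond. The acetal would not survive the Lewis acid used earlier and the ester would not survive the organolithium used later, so the exchange is placed here and done in one flask. The ester must be cleaved without touching the aldehyde or alkyne, and the aryloxide 8 must be alkylated on oxygen.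

7 ⇒ 4 + 5 (through 6). The O1–C2 bond is cut. This puts the quaternary carbon on the C8a oxygen by O-alkylation. Because 4 has a single free hydroxyl, the placement of O1 next to the C8 oxygen is beyond doubt. Five carbons are removed. The forward step must etherify a hindered, hydrogen-bonded phenol at a tertiary carbon.

4 ⇒ 3. The O–CH3 bond on the C8a oxygen is restored. Of three methoxy groups only this one is ortho to the aldehyde, so a chelating Lewis acid can single it out. The other oxygen ortho to the aldehyde must therefore carry a Lewis-acid-inert group and not be a free phenol. This is a deliberate departure from the more obvious plan of unmasking both ortho hydroxyls and then separating them by hindrance alone. That plan would rest on a small steric difference between two chelated phenols, and the first boron chelate would occupy the carbonyl needed to direct the demethylation.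

3 ⇒ 2 ⇒ 1. The ester O–C(=O) bond and then the C4a–CHO bond are cut. 1 already holds all four ring oxygens, three as methyl ethers in the right places, and its two ortho positions are equivalent, so formylation has no regiochemical issue.

## Other disconnections considered

Alternative 1: The cut goes through ring A itself (C6–C7), tracing the arene to an open-chain tetraketide masked as 4-hydroxy-6-(2-oxo-4-phenylbutyl)-2H-pyran-2-one A1. In the forward step Mg(OMe)2 would open the lactone, the carbon between the two ketones would attack the ester carbonyl in a templated Claisen condensation, and aromatisation would give 3-phenyl-1-(2,4,6-trihydroxyphenyl)propan-1-one A2.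
- In its favour: the acyl chain is on the right carbon between two oxygens from the outset, with no protecting group and no organometallic step. On this point it is better than the chosen plan, which must acylate an aryllithium on a chromene. The carbonyl condensation is as dependable mechanistically as the metathesis, and A2 would be reached in fewer steps than 12.
- Against it: A2 lacks the C8 oxygen, has two equivalent ortho hydroxyls of which only one may be methylated, and has two equivalent ring C–H positions, one to be oxygenated and one to carry the pyran. That is four regiochemical decisions after the key step, whereas the chosen plan settles all of them by construction from 1.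
- The ring construction also buys little, since the same triphenol ketone is available by direct C-acylation of the symmetric triphenol.
- Overall it is shorter to the key intermediate but expected to be longer and less selective to the target.

Alternative 2: The cut is the C4a–C5 bond of ring A. In the forward step the cyclobutenone 4-{4-[(tert-butyldimethylsilyl)oxy]-2,2-dimethyl-3,4-dihydro-2H-pyran-6-yl}-4-hydroxy-3-methoxy-2-[2-(2-phenylethyl)-1,3-dithian-2-yl]cyclobut-2-en-1-one A3 would be heated. Four-electron ring opening would give a dienylketene, six-electron closure would form C4a–C5, and tautomerisation would give 4-(tert-butyldimethylsilyloxy)-7-methoxy-2,2-dimethyl-6-[2-(2-phenylethyl)-1,3-dithian-2-yl]chromane-5,8-diol A4.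
- In its favour: every substituent of ring A is placed by the cyclobutenone substitution pattern, and the ring arrives at the hydroquinone level. It therefore addresses the hexasubstituted arene more directly than the chosen plan and needs no oxidation with tetravalent cerium; on these two points it is the better. The pericyclic cascade is as predictable as the metathesis.
- Against it: A3 needs an unsymmetrical cyclobutenedione and a lithiated dihydropyran carrying a silyl ether, joined by a regioselective carbonyl addition.
- A4 is a chromane. It still needs desilylation and dehydration to create C3=C4, and dithiane hydrolysis beside a free hydroquinone, which thiophilic or oxidative reagents would probably take to the quinone, so a reduction would be needed again.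
- In step economy and protecting-group count it is clearly behind the chosen plan.

Alternative 3: The cut is the O1–C2 bond. In the forward step DDQ would abstract hydride from the ring-bound CH2 of the prenyl group of 2-hydroxy-6-methoxy-3-(3-methylbut-2-en-1-yl)-5-(3-phenylpropanoyl)cyclohexa-2,5-diene-1,4-dione A5. The resulting quinone methide would close by an oxa-six-electron electrocyclisation to 7-methoxy-2,2-dimethyl-6-(3-phenylpropanoyl)-2H-chromene-5,8-dione A6, which is the same compound as 18.
- In its favour: A6 is one reduction from the target, against five steps from 12 in the chosen plan, so after the key step this alternative is better in step economy. It also needs no transition-metal catalyst. Since both plans converge on the same quinone, they are equal from there on.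
- Against it: A5 is a fully substituted hydroxyquinone whose preparation contains the whole regiochemical problem (prenyl, acyl, methoxy and hydroxyl in the right order).
- Its hydroxy-para-quinone and hydroxy-ortho-quinone tautomers could close through either oxygen flanking the prenyl group, giving the linear or the angular pyran. The chosen plan fixes O1 by O-alkylation.
- DDQ could also attack the CH2–CH2 unit of the side chain.
- It would be shorter only if A5 were accessible in a few steps, which is the uncertain part.

Key step: step 8

Remark on the chemistry: the target has no stereocentre and its only non-aromatic double bond is held cis by ring B, so no SMILES string of the main route needs a stereodescriptor. Chromene numbering (O1, C2, C3, C4, C4a, C5–C8, C8a) is used for the bicyclic compounds and for the corresponding atoms of their monocyclic precursors.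

## Route

Step 1
Reactants: 1 3,4,5-trimethoxyphenol
Product: 2 6-hydroxy-2,3,4-trimethoxybenzaldehyde
Conditions: MgCl2, Et3N, (CH2O)n, MeCN, reflux; then 1 M HCl
Reagents that add atoms: formaldehyde (used as paraformaldehyde), C=O
Why: Magnesium-mediated ortho-formylation of a phenol (Casnati–Skattebøl reaction): the chelated magnesium phenoxide is attacked by formaldehyde only ortho to oxygen and a second formaldehyde accepts hydride to give the aldehyde. The two ortho positions of 1 are equivalent and the first formyl group deactivates the ring against a second.

Step 2
Reactants: 2 6-hydroxy-2,3,4-trimethoxybenzaldehyde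
Product: 3 2-formyl-3,4,5-trimethoxyphenyl 2,2-dimethylpropanoate
Conditions: t-BuCOCl, Et3N, DMAP (cat.), CH2Cl2, 0 °C → rt
Reagents that add atoms: pivaloyl chloride (2,2-dimethylpropanoyl chloride), CC(C)(C)C(=O)Cl
Why: DMAP-catalysed O-acylation of the only hydroxyl. The hindered ester is inert to BCl3 and to amidine base, and it keeps the native phenol oxygen distinguishable from the one unmasked in the next step.

Step 3
Reactants: 3 2-formyl-3,4,5-trimethoxyphenyl 2,2-dimethylpropanoate
Product: 4 2-formyl-3-hydroxy-4,5-dimethoxyphenyl 2,2-dimethylpropanoate
Conditions: BCl3 (1.2 equiv), CH2Cl2, −78 → 0 °C; then H2O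
Reagents that add atoms: none
Why: Chelation-controlled ortho-demethylation of an aryl methyl ether: boron bound to the aldehyde oxygen bridges to the adjacent methoxy oxygen and chloride removes the methyl group, leaving a six-membered boron chelate that is hydrolysed on work-up. Only one methoxy is ortho to the aldehyde, and the ester carbonyl is a much weaker donor than the electron-rich aldehyde.

Step 4
Reactants: 4 2-formyl-3-hydroxy-4,5-dimethoxyphenyl 2,2-dimethylpropanoate; 5 2-methylbut-3-yn-2-ol
Product: 7 2-formyl-4,5-dimethoxy-3-[(2-methylbut-3-yn-2-yl)oxy]phenyl 2,2-dimethylpropanoate, via propargylic trifluoroacetate 6 (not isolated)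
Conditions: 5, (CF3CO)2O, DBU, MeCN, −5 °C; then 4, DBU, CuCl2·2H2O (cat.), MeCN, 0 °C
Reagents that add atoms: none
Why: Copper-catalysed propargylic etherification of a phenol: the copper acetylide of 6 ionises to a copper-stabilised propargylic cation that the phenoxide captures at the tertiary carbon. Since 4 has one free hydroxyl, the ether can only form on the oxygen that becomes O1.

Step 5
Reactants: 7 2-formyl-4,5-dimethoxy-3-[(2-methylbut-3-yn-2-yl)oxy]phenyl 2,2-dimethylpropanoate
Product: 9 3,4-dimethoxy-6-(methoxymethoxy)-2-[(2-methylbut-3-yn-2-yl)oxy]benzaldehyde, via sodium phenolate 8 (not isolated)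
Conditions: NaOMe (1.05 equiv), THF/DMF, 0 °C; then MeOCH2Cl, 0 °C → rt
Reagents that add atoms: chloromethyl methyl ether, COCCl
Why: Transesterification followed by Williamson-type O-alkylation in one flask: methoxide takes the acyl group of the activated aryl ester (the leaving aryloxide is stabilised by the ortho aldehyde) and the aryloxide is then capped as the methoxymethyl ether. The by-product ester is inert, and the aldehyde, which cannot enolise, and the alkyne are untouched.

Step 6
Reactants: 9 3,4-dimethoxy-6-(methoxymethoxy)-2-[(2-methylbut-3-yn-2-yl)oxy]benzaldehyde
Product: 10 3,4-dimethoxy-6-(methoxymethoxy)-2-[(2-methylbut-3-en-2-yl)oxy]benzaldehyde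
Conditions: H2 (1 atm), Pd/CaCO3 poisoned with Pb(OAc)2, quinoline, EtOAc, rt
Reagents that add atoms: none
Why: Lindlar semihydrogenation: the terminal alkyne binds to the poisoned palladium surface far more strongly than the product alkene, so uptake should stop after one equivalent. The aldehyde and the aryl ethers are not reduced under these conditions.

Step 7
Reactants: 10 3,4-dimethoxy-6-(methoxymethoxy)-2-[(2-methylbut-3-en-2-yl)oxy]benzaldehyde
Product: 11 2-ethenyl-4,5-dimethoxy-1-(methoxymethoxy)-3-[(2-methylbut-3-en-2-yl)oxy]benzene
Conditions: Ph3PCH3Br, KOt-Bu, THF, 0 °C → rt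
Reagents that add atoms: methyltriphenylphosphonium bromide, C[P+](c1ccccc1)(c1ccccc1)c1ccccc1.[Br-]
Why: Wittig methylenation of an aldehyde that cannot enolise; the small unstabilised ylide tolerates the two ortho alkoxy groups. The cold basic medium leaves the acetal and the thermally and acid-labile tertiary allyl aryl ether intact.

Step 8
Reactants: 11 2-ethenyl-4,5-dimethoxy-1-(methoxymethoxy)-3-[(2-methylbut-3-en-2-yl)oxy]benzene
Product: 12 7,8-dimethoxy-5-(methoxymethoxy)-2,2-dimethyl-2H-chromene
Conditions: RuCl2(=CHPh)(PCy3)(H2IMes) (second-generation Grubbs catalyst, 5 mol %), CH2Cl2 (0.01 M), 25–40 °C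
Reagents that add atoms: none
Why: Ring-closing olefin metathesis by the Chauvin mechanism: the ruthenium benzylidene exchanges with the more accessible vinyl group on C4a, the new arylidene adds across the alkene of the tertiary ether to a ruthenacyclobutane, and cycloreversion forms C3=C4 while the methylidene carries the chain and ethene leaves. The closest known reaction type is the ring-closing metathesis of 2-vinylaryl allyl ethers to 2H-chromenes. Ring B closes as a six-membered oxacycle by joining the two terminal alkene carbons of a 1,7-diene whose ends are held ortho on the arene, and the endocyclic alkene is necessarily cis. No stereocentre is formed, so no controlling element is needed. The selectivity required is cyclisation over intermolecular metathesis and over [3,3]-migration of the 1,1-dimethylallyl group toward the open C6 position. The rigid ortho arrangement and the gem-dimethyl group at C2 favour closure, high dilution suppresses dimerisation, and 25–40 °C is well below the temperature at which such ethers rearrange. Loss of ethene makes the closure irreversible. The acetal and methyl ethers are inert to the carbene.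

Step 9
Reactants: 13 3-phenylpropanoic acid
Product: 14 N-methoxy-N-methyl-3-phenylpropanamide
Conditions: MeNH(OMe)·HCl, EDC·HCl, Et3N, DMAP (cat.), CH2Cl2, 0 °C → rt
Reagents that add atoms: N,O-dimethylhydroxylamine hydrochloride, CNOC.Cl
Why: Carbodiimide-mediated amide coupling of an unhindered acid with a secondary hydroxylamine, giving the Weinreb amide; there is no competing functionality.

Step 10
Reactants: 12 7,8-dimethoxy-5-(methoxymethoxy)-2,2-dimethyl-2H-chromene; 14 N-methoxy-N-methyl-3-phenylpropanamide
Product: 16 1-[7,8-dimethoxy-5-(methoxymethoxy)-2,2-dimethyl-2H-chromen-6-yl]-3-phenylpropan-1-one, via 6-lithiochromene 15 (not isolated)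
Conditions: n-BuLi, THF, −20 → 0 °C; then 14, −78 °C → rt; then H2O
Reagents that add atoms: none
Why: Directed ortho-metalation followed by Weinreb ketone synthesis: C6–H is the only arene hydrogen and is acidified and coordinated by the flanking acetal and methoxy oxygens. The chelated tetrahedral adduct of 15 with 14 does not collapse until work-up, so a second addition cannot occur.

Step 11
Reactants: 16 1-[7,8-dimethoxy-5-(methoxymethoxy)-2,2-dimethyl-2H-chromen-6-yl]-3-phenylpropan-1-one
Product: 17 1-(5-hydroxy-7,8-dimethoxy-2,2-dimethyl-2H-chromen-6-yl)-3-phenylpropan-1-one
Conditions: 2 M HCl, MeOH, rt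
Reagents that add atoms: none
Why: Acid-catalysed acetal exchange with methanol; an aryl methoxymethyl ether ortho to a ketone is especially labile because the released phenol is held in a hydrogen bond to the carbonyl. Dilute acid at room temperature should spare the C3=C4 alkene and the C2–O1 bond.

Step 12
Reactants: 17 1-(5-hydroxy-7,8-dimethoxy-2,2-dimethyl-2H-chromen-6-yl)-3-phenylpropan-1-one
Product: 18 7-methoxy-2,2-dimethyl-6-(3-phenylpropanoyl)-2H-chromene-5,8-dione
Conditions: (NH4)2Ce(NO3)6 (2.2 equiv), MeCN/H2O, 0 °C
Reagents that add atoms: water, O
Why: Oxidative demethylation of a para-methoxyphenol: tetravalent cerium removes two electrons from the phenol, water adds at C8 of the resulting cation and methanol is expelled to give the para-quinone. The C7 methoxy is not para to the phenol and is retained, and both positions ortho to C5–OH carry carbon, so no ortho-quinone can form.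

Step 13
Reactants: 18 7-methoxy-2,2-dimethyl-6-(3-phenylpropanoyl)-2H-chromene-5,8-dione
Product: 19 1-(5,8-dihydroxy-7-methoxy-2,2-dimethyl-2H-chromen-6-yl)-3-phenylpropan-1-one (Flemistrictin D)
Conditions: Na2S2O4, EtOAc/H2O, rt, under N2
Reagents that add atoms: none
Why: Dithionite reduction of a quinone to its hydroquinone, a two-electron, two-proton transfer that does not touch the aryl ketone or the C3=C4 alkene. The product is stabilised by the hydrogen bond between C5–OH and the ketone.

## Compound list

1 | 3,4,5-trimethoxyphenol | COc1cc(O)cc(OC)c1OC | starting material
2 | 6-hydroxy-2,3,4-trimethoxybenzaldehyde | COc1cc(O)c(C=O)c(OC)c1OC | intermediate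
3 | 2-formyl-3,4,5-trimethoxyphenyl 2,2-dimethylpropanoate | COc1cc(OC(=O)C(C)(C)C)c(C=O)c(OC)c1OC | intermediate
4 | 2-formyl-3-hydroxy-4,5-dimethoxyphenyl 2,2-dimethylpropanoate | COc1cc(OC(=O)C(C)(C)C)c(C=O)c(O)c1OC | intermediate
5 | 2-methylbut-3-yn-2-ol | CC(C)(O)C#C | starting material
6 | 2-methylbut-3-yn-2-yl trifluoroacetate | CC(C)(C#C)OC(=O)C(F)(F)F | intermediate (not isolated)
7 | 2-formyl-4,5-dimethoxy-3-[(2-methylbut-3-yn-2-yl)oxy]phenyl 2,2-dimethylpropanoate | COc1cc(OC(=O)C(C)(C)C)c(C=O)c(OC(C)(C)C#C)c1OC | intermediate
8 | sodium 2-formyl-4,5-dimethoxy-3-[(2-methylbut-3-yn-2-yl)oxy]phenolate | COc1cc([O-])c(C=O)c(OC(C)(C)C#C)c1OC.[Na+] | intermediate (not isolated)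
9 | 3,4-dimethoxy-6-(methoxymethoxy)-2-[(2-methylbut-3-yn-2-yl)oxy]benzaldehyde | COc1cc(OCOC)c(C=O)c(OC(C)(C)C#C)c1OC | intermediate
10 | 3,4-dimethoxy-6-(methoxymethoxy)-2-[(2-methylbut-3-en-2-yl)oxy]benzaldehyde | COc1cc(OCOC)c(C=O)c(OC(C)(C)C=C)c1OC | intermediate
11 | 2-ethenyl-4,5-dimethoxy-1-(methoxymethoxy)-3-[(2-methylbut-3-en-2-yl)oxy]benzene | COc1cc(OCOC)c(C=C)c(OC(C)(C)C=C)c1OC | intermediate
12 | 7,8-dimethoxy-5-(methoxymethoxy)-2,2-dimethyl-2H-chromene | COc1cc(OCOC)c2C=CC(C)(C)Oc2c1OC | intermediate
13 | 3-phenylpropanoic acid | OC(=O)CCc1ccccc1 | starting material
14 | N-methoxy-N-methyl-3-phenylpropanamide | CON(C)C(=O)CCc1ccccc1 | intermediate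
15 | [7,8-dimethoxy-5-(methoxymethoxy)-2,2-dimethyl-2H-chromen-6-yl]lithium | [Li]c1c(OC)c(OC)c2OC(C)(C)C=Cc2c1OCOC | intermediate (not isolated)
16 | 1-[7,8-dimethoxy-5-(methoxymethoxy)-2,2-dimethyl-2H-chromen-6-yl]-3-phenylpropan-1-one | COc1c(C(=O)CCc3ccccc3)c(OCOC)c2C=CC(C)(C)Oc2c1OC | intermediate
17 | 1-(5-hydroxy-7,8-dimethoxy-2,2-dimethyl-2H-chromen-6-yl)-3-phenylpropan-1-one | COc1c(C(=O)CCc3ccccc3)c(O)c2C=CC(C)(C)Oc2c1OC | intermediate
18 | 7-methoxy-2,2-dimethyl-6-(3-phenylpropanoyl)-2H-chromene-5,8-dione | COC1=C(C(=O)CCc2ccccc2)C(=O)C2=C(OC(C)(C)C=C2)C1=O | intermediate
19 | 1-(5,8-dihydroxy-7-methoxy-2,2-dimethyl-2H-chromen-6-yl)-3-phenylpropan-1-one (Flemistrictin D) | COc1c(O)c2c(c(O)c1C(=O)CCc1ccccc1)C=CC(C)(C)O2 | target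

## Step count and least certain steps

Total: 13 steps. Longest linear sequence: 12 steps (steps 1–8 and 10–13, from 1 to 19). Step 9 is a one-step branch from 13. Steps 4 and 5 each combine two operations in one flask.

Step 8 (key step). The most likely failure is slow turnover. The arylidene formed on the vinyl group has ether oxygens in both ortho positions and can rest as an oxygen-chelated species, and the partner alkene sits beside a quaternary carbon. If this is answered by heating, sigmatropic migration of the 1,1-dimethylallyl group toward C6 and ionisation of the C2–O bond begin to compete, and at higher concentration intermolecular metathesis of the vinyl group takes over. The fallback leaves metathesis altogether and uses the classical coumarin-to-chromene conversion; it sets out from 4 and returns at 12. 4 is heated with Ph3P=CHCO2Et in N,N-diethylaniline (Wittig olefination followed by lactonisation) to give 7,8-dimethoxy-2-oxo-2H-chromen-5-yl 2,2-dimethylpropanoate F1. K2CO3 in MeOH followed by acidification removes the ester and recloses the lactone to 5-hydroxy-7,8-dimethoxy-2H-chromen-2-one F2. MeOCH2Cl and i-Pr2NEt give 7,8-dimethoxy-5-(methoxymethoxy)-2H-chromen-2-one F3. Two equivalents of MeLi add to the lactone carbonyl and open it to 2-[(1Z)-3-hydroxy-3-methylbut-1-en-1-yl]-5,6-dimethoxy-3-(methoxymethoxy)phenol F4, whose cis geometry is inherited from the lactone. On gentle warming with a trace of acetic acid it should lose water and close to 12.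

Step 4. The most likely failure is poor conversion in the etherification. The hydroxyl of 4 is tied up in a hydrogen bond to the aldehyde and is flanked on both sides, so elimination of 6 to the enyne and its hydrolysis can outrun C–O bond formation. The fallback forms the tertiary ether through an allylpalladium electrophile; it sets out from 4 and returns at 10. tert-Butyl 2-methylbut-3-en-2-yl carbonate F5 (from 2-methylbut-3-en-2-ol and di-tert-butyl dicarbonate) and Pd(PPh3)4 in THF at 0 °C are used. Zerovalent palladium ionises the carbonate, carbon dioxide is lost, the tert-butoxide deprotonates the phenol, and the phenoxide attacks the more substituted terminus of the allyl complex (Tsuji–Trost O-allylation). This gives 2-formyl-4,5-dimethoxy-3-[(2-methylbut-3-en-2-yl)oxy]phenyl 2,2-dimethylpropanoate F6. The one-flask ester-to-acetal exchange of step 5, now passing through sodium 2-formyl-4,5-dimethoxy-3-[(2-methylbut-3-en-2-yl)oxy]phenolate F7, then gives 10 directly, so 7, 9 and the semihydrogenation are bypassed.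

Step 10. The most likely failure is incomplete acyl transfer. 15 is flanked by two alkoxy groups and may act as a base toward the α-methylene of 14 instead of adding to its carbonyl, which would return 12 on work-up; prolonged warming to force the addition would invite attack of the organolithium on C3=C4. The fallback replaces the amide by an aldehyde and adds an oxidation; it sets out from 15 and returns at 16. 15 is quenched at −78 °C with 3-phenylpropanal, a far more reactive electrophile, to give racemic 1-[7,8-dimethoxy-5-(methoxymethoxy)-2,2-dimethyl-2H-chromen-6-yl]-3-phenylpropan-1-ol F8, and Dess–Martin periodinane oxidises the benzylic alcohol to 16.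

Step 12. The most likely failure is loss of the C7 methoxy group by addition of water and elimination of methanol once 18 has formed, since in the quinone this group is the β-alkoxy substituent of an enone flanked by two carbonyls. One-electron oxidation of the electron-rich C3=C4 alkene is a second risk. The fallback moves the change of oxidation level ahead of the acylation so that no acylquinone meets aqueous oxidant; it sets out from 12 and returns at 19. 2 M HCl in MeOH converts 12 into 7,8-dimethoxy-2,2-dimethyl-2H-chromen-5-ol F9. (NH4)2Ce(NO3)6 gives 7-methoxy-2,2-dimethyl-2H-chromene-5,8-dione F10, a simple methoxyquinone without the activating acyl group. Na2S2O4 reduces it to 7-methoxy-2,2-dimethyl-2H-chromene-5,8-diol F11, which is protected at once with MeOCH2Cl and NaH as 7-methoxy-5,8-bis(methoxymethoxy)-2,2-dimethyl-2H-chromene F12. n-BuLi metalates the single arene C–H to [7-methoxy-5,8-bis(methoxymethoxy)-2,2-dimethyl-2H-chromen-6-yl]lithium F13, which is acylated with 14 to 1-[7-methoxy-5,8-bis(methoxymethoxy)-2,2-dimethyl-2H-chromen-6-yl]-3-phenylpropan-1-one F14. 2 M HCl in MeOH removes both acetals and gives 19.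

## Further compounds

F1 | step 8 | 7,8-dimethoxy-2-oxo-2H-chromen-5-yl 2,2-dimethylpropanoate | COc1cc(OC(=O)C(C)(C)C)c2C=CC(=O)Oc2c1OC
F2 | step 8 | 5-hydroxy-7,8-dimethoxy-2H-chromen-2-one | COc1cc(O)c2C=CC(=O)Oc2c1OC
F3 | step 8 | 7,8-dimethoxy-5-(methoxymethoxy)-2H-chromen-2-one | COc1cc(OCOC)c2C=CC(=O)Oc2c1OC
F4 | step 8 | 2-[(1Z)-3-hydroxy-3-methylbut-1-en-1-yl]-5,6-dimethoxy-3-(methoxymethoxy)phenol | COc1cc(OCOC)c(/C=C\C(C)(C)O)c(O)c1OC
F5 | step 4 | tert-butyl 2-methylbut-3-en-2-yl carbonate | CC(C)(C)OC(=O)OC(C)(C)C=C
F6 | step 4 | 2-formyl-4,5-dimethoxy-3-[(2-methylbut-3-en-2-yl)oxy]phenyl 2,2-dimethylpropanoate | COc1cc(OC(=O)C(C)(C)C)c(C=O)c(OC(C)(C)C=C)c1OC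
F7 | step 4 | sodium 2-formyl-4,5-dimethoxy-3-[(2-methylbut-3-en-2-yl)oxy]phenolate | COc1cc([O-])c(C=O)c(OC(C)(C)C=C)c1OC.[Na+]
F8 | step 10 | 1-[7,8-dimethoxy-5-(methoxymethoxy)-2,2-dimethyl-2H-chromen-6-yl]-3-phenylpropan-1-ol (racemic) | COc1c(C(O)CCc3ccccc3)c(OCOC)c2C=CC(C)(C)Oc2c1OC
F9 | step 12 | 7,8-dimethoxy-2,2-dimethyl-2H-chromen-5-ol | COc1cc(O)c2C=CC(C)(C)Oc2c1OC
F10 | step 12 | 7-methoxy-2,2-dimethyl-2H-chromene-5,8-dione | COC1=CC(=O)C2=C(OC(C)(C)C=C2)C1=O
F11 | step 12 | 7-methoxy-2,2-dimethyl-2H-chromene-5,8-diol | COc1cc(O)c2C=CC(C)(C)Oc2c1O
F12 | step 12 | 7-methoxy-5,8-bis(methoxymethoxy)-2,2-dimethyl-2H-chromene | COc1cc(OCOC)c2C=CC(C)(C)Oc2c1OCOC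
F13 | step 12 | [7-methoxy-5,8-bis(methoxymethoxy)-2,2-dimethyl-2H-chromen-6-yl]lithium | [Li]c1c(OC)c(OCOC)c2OC(C)(C)C=Cc2c1OCOC
F14 | step 12 | 1-[7-methoxy-5,8-bis(methoxymethoxy)-2,2-dimethyl-2H-chromen-6-yl]-3-phenylpropan-1-one | COc1c(C(=O)CCc3ccccc3)c(OCOC)c2C=CC(C)(C)Oc2c1OCOC
A1 | alternative 1 | 4-hydroxy-6-(2-oxo-4-phenylbutyl)-2H-pyran-2-one | O=C(CCc1ccccc1)CC1=CC(O)=CC(=O)O1
A2 | alternative 1 | 3-phenyl-1-(2,4,6-trihydroxyphenyl)propan-1-one | O=C(CCc1ccccc1)c1c(O)cc(O)cc1O
A3 | alternative 2 | 4-{4-[(tert-butyldimethylsilyl)oxy]-2,2-dimethyl-3,4-dihydro-2H-pyran-6-yl}-4-hydroxy-3-methoxy-2-[2-(2-phenylethyl)-1,3-dithian-2-yl]cyclobut-2-en-1-one | COC1=C(C2(CCc3ccccc3)SCCCS2)C(=O)C1(O)C4=CC(O[Si](C)(C)C(C)(C)C)CC(C)(C)O4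
A4 | alternative 2 | 4-(tert-butyldimethylsilyloxy)-7-methoxy-2,2-dimethyl-6-[2-(2-phenylethyl)-1,3-dithian-2-yl]chromane-5,8-diol | COc1c(O)c2OC(C)(C)CC(O[Si](C)(C)C(C)(C)C)c2c(O)c1C1(CCc2ccccc2)SCCCS1
A5 | alternative 3 | 2-hydroxy-6-methoxy-3-(3-methylbut-2-en-1-yl)-5-(3-phenylpropanoyl)cyclohexa-2,5-diene-1,4-dione | O=C1C(O)=C(CC=C(C)C)C(=O)C(C(=O)CCc2ccccc2)=C1OC
A6 | alternative 3 | 7-methoxy-2,2-dimethyl-6-(3-phenylpropanoyl)-2H-chromene-5,8-dione | COC1=C(C(=O)CCc2ccccc2)C(=O)C2=C(OC(C)(C)C=C2)C1=O
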